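Rings are lettered A to H from the 2,4,6-trihydroxyphenoxy terminus to the 3,4,5-trihydroxyphenoxy terminus; in each ring, carbon 1 is the carbon whose ether oxygen points toward ring A (for ring A itself, carbon 1 is its ether carbon).
Enabling feature: rings G, E and C each bear oxygen on five adjacent carbons (carbons 1, 6, 5, 4 and 3) and hydrogen only on carbon 2; carbons 1, 6, 5 and 4 map onto the four carbons of squaric acid and carbons 2 and 3 onto ethyl vinyl ether, so these rings are assembled by cyclobutenone ring expansion instead of arene oxidation.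
Retrosynthetic cuts, in order: all twenty O-alkyl bonds; the hindered aryl C–O bonds at carbon 1 of ring A and at carbon 4 of rings B, D and F (each to a phenol and 4-bromo-3,5-dimethoxybenzaldehyde, whose formyl group is a latent hydroxyl); the bond between carbons 1 and 2 of rings G, E and C (to 4-(1-ethoxyvinyl)cyclobutenones); the ether bonds at carbon 6 of those rings (to a phenol and a squaric ester chloride).
Forward order: the chain grows one ring at a time from the ring H end. Ring H is purchased, G is built by ring expansion, F is attached (aryl ether coupling, then Baeyer–Villiger), E is built, D attached, C built, B and A attached, and all alkyl ethers are cleaved last; G, E and C are the only rings constructed, in that order.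
Stereochemistry: the target has no stereocentre; the single racemic quaternary carbon of each cyclobutenone becomes an sp2 ring carbon on expansion.

Key step: step 6

Assumption: the tertiary lithium alkoxide of each squarate adduct is methylated on oxygen before heating, so that every ring expansion delivers a phenol with one free hydroxyl instead of an air-sensitive hydroquinone; all phenols and the final polyphenol are handled under argon.
Remark: 1-ethoxyvinyllithium 7 is a reagent solution that does not keep; step 4 is carried out afresh, and the solution titrated, on the day of each of its three uses (steps 5, 10 and 15), and it is counted as one step.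

Step 1
Reactants: 1 squaric acid (3,4-dihydroxycyclobut-3-ene-1,2-dione)
Product: 2 squaryl dichloride (3,4-dichlorocyclobut-3-ene-1,2-dione)
Conditions: (COCl)2, DMF (cat.), ClCH2CH2Cl, 50 °C
Reagents that add atoms: oxalyl chloride, ClC(=O)C(=O)Cl
Why: DMF-catalysed (Vilsmeier-type) chlorination with oxalyl chloride turns both vinylogous carboxylic acid hydroxyls into chlorides, the standard preparation of squaryl dichloride.

Step 2
Reactants: 2 squaryl dichloride
Product: 3 3-chloro-4-methoxycyclobut-3-ene-1,2-dione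
Conditions: MeOH (1.0 equiv), Et2O, 0 °C to rt
Reagents that add atoms: methanol, CO
Why: Addition–elimination at one vinylogous acyl chloride carbon (mono-esterification) should stop at the ester chloride, because the methoxy group just introduced donates into the dione and slows the second substitution, a known way to squaric ester chlorides.

Step 3
Reactants: 3 3-chloro-4-methoxycyclobut-3-ene-1,2-dione; 4 3,4,5-trimethoxyphenol
Product: 5 3-methoxy-4-(3,4,5-trimethoxyphenoxy)cyclobut-3-ene-1,2-dione
Conditions: i-Pr2NEt, CH2Cl2, −78 to 0 °C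
Reagents that add atoms: none
Why: Vinylogous O-acylation of the phenol (addition–elimination at the chlorine-bearing carbon) is far easier than displacement of methoxide, and the amine base at low temperature keeps the electron-rich phenoxide reacting at oxygen, so the mixed aryl methyl squarate should form without any aryl C–O coupling.

Step 4
Reactants: 6 ethyl vinyl ether
Product: 7 1-ethoxyvinyllithium (titrated THF solution; used the same day)
Conditions: t-BuLi (pentane), THF, −78 to 0 °C, then recooled to −78 °C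
Reagents that add atoms: tert-butyllithium, [Li]C(C)(C)C
Why: α-Lithiation of an enol ether by t-BuLi, assisted by the ether oxygen, is the standard preparation of this acyl anion equivalent, and making it in its own flask allows titration so that one equivalent meets each squarate.

Step 5
Reactants: 5 3-methoxy-4-(3,4,5-trimethoxyphenoxy)cyclobut-3-ene-1,2-dione; 7 1-ethoxyvinyllithium
Product: 9 racemic 4-(1-ethoxyvinyl)-3,4-dimethoxy-2-(3,4,5-trimethoxyphenoxy)cyclobut-2-en-1-one, via lithium alkoxide 8 (not isolated)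
Conditions: 7 (1.05 equiv), THF, −78 °C; then MeOTf, −78 to 0 °C
Reagents that add atoms: methyl trifluoromethanesulfonate, COS(=O)(=O)C(F)(F)F
Why: 1,2-Addition of an α-alkoxyvinyllithium to a squarate ester and in situ O-methylation of the tertiary alkoxide with MeOTf are both standard in squarate chemistry; attack is expected at the carbonyl that is conjugated through the ring C=C with the weaker aryloxy donor and flanked by the small methoxy group, so the carbinol carbon ends next to the methoxy-bearing carbon and the surviving carbonyl next to the aryloxy-bearing carbon, and the new quaternary stereocentre forms as a racemate that step 6 erases.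

Step 6
Reactants: 9 racemic 4-(1-ethoxyvinyl)-3,4-dimethoxy-2-(3,4,5-trimethoxyphenoxy)cyclobut-2-en-1-one
Product: 12 5-ethoxy-3,4-dimethoxy-2-(3,4,5-trimethoxyphenoxy)phenol (rings G and H; hydroxyl on carbon 1 of ring G free), via dienylketene 10 (not isolated), via cyclohexadienone 11 (not isolated)
Conditions: toluene (degassed, 0.02 M), 110 °C
Reagents that add atoms: none
Why: On heating, 9 should undergo conrotatory 4π electrocyclic opening of the bond between its carbonyl carbon and its quaternary carbon to the (3Z)-dienylketene 10, and a thermally allowed 6π electrocyclization between the ketene carbon and the CH2 terminus of the ethoxyvinyl group then joins carbons 1 and 2 of ring G and gives cyclohexa-2,4-dienone 11, which enolizes to phenol 12. The closest known reaction type is the Moore ring expansion of squarate-derived 4-alkenyl-4-alkoxy- or 4-hydroxycyclobutenones to hydroquinone monoethers and hydroquinones. Ring G is the only ring formed and closes by 6π electrocyclization of the dienylketene (a 1,3,5-hexatriene whose first double bond is the ketene C=C), while the strained four-membered ring is consumed. No stereocentre is created, and the racemic quaternary carbon of 9 becomes the sp2 carbon 4 of ring G. The step needs torquoselectivity, outward rotation of the methoxy group on the quaternary carbon so that the ethoxyvinyl group turns inward next to the ketene, which the strong outward preference of oxygen donors in cyclobutene openings secures; the methyl cap also rules out closure of the ketene onto a free hydroxyl to give a furanone. The substituents of 9 map directly onto ring G as hydroxyl on carbon 1, hydrogen on carbon 2, ethoxy on carbon 3, methoxy on carbons 4 and 5 and the ether to ring H on carbon 6, leaving one free hydroxyl for the next ether bond.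

Step 7
Reactants: 12 5-ethoxy-3,4-dimethoxy-2-(3,4,5-trimethoxyphenoxy)phenol; 13 4-bromo-3,5-dimethoxybenzaldehyde
Product: 14 4-[5-ethoxy-3,4-dimethoxy-2-(3,4,5-trimethoxyphenoxy)phenoxy]-3,5-dimethoxybenzaldehyde (rings F to H; formyl on carbon 1 of ring F)
Conditions: CuI (20 mol %), picolinic acid (40 mol %), K3PO4, DMSO, 100 °C
Reagents that add atoms: none
Why: Ligand-accelerated Ullmann diaryl ether synthesis (CuI, picolinic acid, K3PO4, DMSO) is a combination established for hindered diaryl ethers; the para-formyl group makes the doubly ortho-substituted C–Br bond electron-poor and later serves as a latent hydroxyl, and 12 offers a single free hydroxyl.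

Step 8
Reactants: 14 4-[5-ethoxy-3,4-dimethoxy-2-(3,4,5-trimethoxyphenoxy)phenoxy]-3,5-dimethoxybenzaldehyde
Product: 16 4-[5-ethoxy-3,4-dimethoxy-2-(3,4,5-trimethoxyphenoxy)phenoxy]-3,5-dimethoxyphenol (trimer of rings F to H; hydroxyl on carbon 1 of ring F free), via aryl formate 15 (not isolated)
Conditions: mCPBA, CH2Cl2, 0 °C to rt; then K2CO3 (cat.), MeOH, rt
Reagents that add atoms: 3-chloroperoxybenzoic acid, OOC(=O)c1cccc(Cl)c1
Why: Baeyer–Villiger oxidation of an electron-rich benzaldehyde with aryl migration, as in the conversion of 3,4,5-trimethoxybenzaldehyde into 3,4,5-trimethoxyphenol, should give formate 15, which is methanolysed only after excess peracid has been removed by a reductive wash so that the liberated electron-rich phenol never meets oxidant.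

Step 9
Reactants: 16 trimer phenol (rings F to H); 3 3-chloro-4-methoxycyclobut-3-ene-1,2-dione
Product: 17 3-methoxy-4-(aryloxy)cyclobut-3-ene-1,2-dione in which the aryloxy group is 16 bonded through the oxygen on carbon 1 of its ring F
Conditions: i-Pr2NEt, CH2Cl2, −78 to 0 °C
Reagents that add atoms: none
Why: The same vinylogous O-acylation (addition–elimination on the ester chloride) as in step 3, now on the unhindered ring F hydroxyl of 16, makes the future ether between carbon 6 of ring E and carbon 1 of ring F without aryl coupling.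

Step 10
Reactants: 17 methyl aryl squarate of 16; 7 1-ethoxyvinyllithium
Product: 19 racemic 4-(1-ethoxyvinyl)-3,4-dimethoxy-2-(aryloxy)cyclobut-2-en-1-one in which the aryloxy group is 16 bonded through the oxygen on carbon 1 of its ring F, via lithium alkoxide 18 (not isolated)
Conditions: 7 (1.05 equiv), THF, −78 °C; then MeOTf, −78 to 0 °C
Reagents that add atoms: methyl trifluoromethanesulfonate, COS(=O)(=O)C(F)(F)F
Why: The same 1,2-addition of the α-alkoxyvinyllithium and MeOTf trapping as in step 5 should apply, with the same electronic and steric bias toward the carbonyl conjugated with the aryloxy group; the aryl ethers are inert to the vinyllithium at −78 °C and the racemic quaternary centre is erased in step 11.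

Step 11
Reactants: 19 cyclobutenone carrying the aryloxy group made of rings F to H
Product: 22 5-ethoxy-3,4-dimethoxy-2-(aryloxy)phenol in which the aryloxy group is 16 bonded through the oxygen on carbon 1 of its ring F (tetramer of rings E to H; hydroxyl on carbon 1 of ring E free), via dienylketene 20 (not isolated), via cyclohexadienone 21 (not isolated)
Conditions: toluene (degassed, 0.02 M), 110 °C
Reagents that add atoms: none
Why: Moore ring expansion as in step 6 (4π opening to dienylketene 20, 6π electrocyclization joining carbons 1 and 2 of ring E, enolization of 21) closes ring E and leaves the hydroxyl on its carbon 1 as the only free one.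

Step 12
Reactants: 22 tetramer phenol (rings E to H); 13 4-bromo-3,5-dimethoxybenzaldehyde
Product: 23 3,5-dimethoxy-4-(aryloxy)benzaldehyde in which the aryloxy group is 22 bonded through the oxygen on carbon 1 of its ring E (rings D to H; formyl on carbon 1 of ring D)
Conditions: CuI (20 mol %), picolinic acid (40 mol %), K3PO4, DMSO, 100 °C
Reagents that add atoms: none
Why: CuI-catalysed Ullmann-type diaryl ether coupling as in step 7 joins the ring E oxygen to carbon 4 of ring D, supplied by 13.

Step 13
Reactants: 23 pentamer aldehyde (rings D to H)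
Product: 25 3,5-dimethoxy-4-(aryloxy)phenol in which the aryloxy group is 22 bonded through the oxygen on carbon 1 of its ring E (pentamer of rings D to H; hydroxyl on carbon 1 of ring D free), via aryl formate 24 (not isolated)
Conditions: mCPBA, CH2Cl2, 0 °C to rt; then K2CO3 (cat.), MeOH, rt
Reagents that add atoms: 3-chloroperoxybenzoic acid, OOC(=O)c1cccc(Cl)c1
Why: Baeyer–Villiger oxidation and formate methanolysis as in step 8 should unmask the hydroxyl on carbon 1 of ring D.

Step 14
Reactants: 25 pentamer phenol (rings D to H); 3 3-chloro-4-methoxycyclobut-3-ene-1,2-dione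
Product: 26 3-methoxy-4-(aryloxy)cyclobut-3-ene-1,2-dione in which the aryloxy group is 25 bonded through the oxygen on carbon 1 of its ring D
Conditions: i-Pr2NEt, CH2Cl2, −78 to 0 °C
Reagents that add atoms: none
Why: Vinylogous O-acylation by addition–elimination as in steps 3 and 9 places the ring D oxygen on the squarate carbon that becomes carbon 6 of ring C.

Step 15
Reactants: 26 methyl aryl squarate of 25; 7 1-ethoxyvinyllithium
Product: 28 racemic 4-(1-ethoxyvinyl)-3,4-dimethoxy-2-(aryloxy)cyclobut-2-en-1-one in which the aryloxy group is 25 bonded through the oxygen on carbon 1 of its ring D, via lithium alkoxide 27 (not isolated)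
Conditions: 7 (1.05 equiv), THF, −78 °C; then MeOTf, −78 to 0 °C
Reagents that add atoms: methyl trifluoromethanesulfonate, COS(=O)(=O)C(F)(F)F
Why: 1,2-Addition of 1-ethoxyvinyllithium to the squarate carbonyl conjugated with the aryloxy group and MeOTf trapping as in steps 5 and 10; the racemic quaternary centre is erased in step 16.

Step 16
Reactants: 28 cyclobutenone carrying the aryloxy group made of rings D to H
Product: 31 5-ethoxy-3,4-dimethoxy-2-(aryloxy)phenol in which the aryloxy group is 25 bonded through the oxygen on carbon 1 of its ring D (hexamer of rings C to H; hydroxyl on carbon 1 of ring C free), via dienylketene 29 (not isolated), via cyclohexadienone 30 (not isolated)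
Conditions: toluene (degassed, 0.02 M), 110 °C
Reagents that add atoms: none
Why: Moore ring expansion as in steps 6 and 11 closes ring C by 6π electrocyclization that joins its carbons 1 and 2 and leaves the hydroxyl on carbon 1 free.

Step 17
Reactants: 31 hexamer phenol (rings C to H); 13 4-bromo-3,5-dimethoxybenzaldehyde
Product: 32 3,5-dimethoxy-4-(aryloxy)benzaldehyde in which the aryloxy group is 31 bonded through the oxygen on carbon 1 of its ring C (rings B to H; formyl on carbon 1 of ring B)
Conditions: CuI (20 mol %), picolinic acid (40 mol %), K3PO4, DMSO, 100 °C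
Reagents that add atoms: none
Why: CuI-catalysed Ullmann-type diaryl ether coupling as in step 7 joins the ring C oxygen to carbon 4 of ring B, supplied by 13.

Step 18
Reactants: 32 heptamer aldehyde (rings B to H)
Product: 34 3,5-dimethoxy-4-(aryloxy)phenol in which the aryloxy group is 31 bonded through the oxygen on carbon 1 of its ring C (heptamer of rings B to H; hydroxyl on carbon 1 of ring B free), via aryl formate 33 (not isolated)
Conditions: mCPBA, CH2Cl2, 0 °C to rt; then K2CO3 (cat.), MeOH, rt
Reagents that add atoms: 3-chloroperoxybenzoic acid, OOC(=O)c1cccc(Cl)c1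
Why: Baeyer–Villiger oxidation and formate methanolysis as in step 8 should unmask the hydroxyl on carbon 1 of ring B.

Step 19
Reactants: 34 heptamer phenol (rings B to H); 13 4-bromo-3,5-dimethoxybenzaldehyde
Product: 35 3,5-dimethoxy-4-(aryloxy)benzaldehyde in which the aryloxy group is 34 bonded through the oxygen on carbon 1 of its ring B (rings A to H; formyl on carbon 4 of ring A)
Conditions: CuI (20 mol %), picolinic acid (40 mol %), K3PO4, DMSO, 100 °C
Reagents that add atoms: none
Why: CuI-catalysed Ullmann-type diaryl ether coupling as in step 7, here easier because the ring B hydroxyl of 34 has no ortho substituent, attaches ring A through its carbon 1.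

Step 20
Reactants: 35 octamer aldehyde (rings A to H)
Product: 37 3,5-dimethoxy-4-(aryloxy)phenol in which the aryloxy group is 34 bonded through the oxygen on carbon 1 of its ring B (octamer; seventeen OMe; three OEt; hydroxyl on carbon 4 of ring A free), via aryl formate 36 (not isolated)
Conditions: mCPBA, CH2Cl2, 0 °C to rt; then K2CO3 (cat.), MeOH, rt
Reagents that add atoms: 3-chloroperoxybenzoic acid, OOC(=O)c1cccc(Cl)c1
Why: Baeyer–Villiger oxidation and formate methanolysis as in step 8 should turn the formyl group into the hydroxyl on carbon 4 of ring A, the last oxygen of the skeleton.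

Step 21
Reactants: 37 octamer phenol (seventeen OMe; three OEt)
Product: 38 CNP0206369.0 (the free octamer with twenty-one hydroxyls)
Conditions: BBr3 (excess), CH2Cl2, −78 °C to rt; H2O quench; argon
Reagents that add atoms: none
Why: In this Lewis acid mediated ether cleavage, BBr3 coordinates each alkoxy oxygen and bromide removes the methyl or ethyl group by SN2, while the seven diaryl ether C(sp2)–O bonds cannot be cleaved this way, so aqueous work-up under argon should release all twenty-one hydroxyls.

Compound list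
1 | squaric acid (3,4-dihydroxycyclobut-3-ene-1,2-dione) | OC1=C(O)C(=O)C1=O | starting material
2 | squaryl dichloride (3,4-dichlorocyclobut-3-ene-1,2-dione) | O=C1C(Cl)=C(Cl)C1=O | intermediate
3 | 3-chloro-4-methoxycyclobut-3-ene-1,2-dione | COC1=C(Cl)C(=O)C1=O | intermediate
4 | 3,4,5-trimethoxyphenol | COc1cc(O)cc(OC)c1OC | starting material
5 | 3-methoxy-4-(3,4,5-trimethoxyphenoxy)cyclobut-3-ene-1,2-dione | COC1=C(Oc2cc(OC)c(OC)c(OC)c2)C(=O)C1=O | intermediate
6 | ethyl vinyl ether | C=COCC | starting material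
7 | 1-ethoxyvinyllithium (titrated THF solution) | [Li]C(=C)OCC | intermediate
8 | lithium 1-(1-ethoxyvinyl)-2-methoxy-4-oxo-3-(3,4,5-trimethoxyphenoxy)cyclobut-2-en-1-olate, racemic (not isolated) | [Li]OC1(C(=C)OCC)C(OC)=C(Oc2cc(OC)c(OC)c(OC)c2)C1=O | intermediate
9 | racemic 4-(1-ethoxyvinyl)-3,4-dimethoxy-2-(3,4,5-trimethoxyphenoxy)cyclobut-2-en-1-one | O=C1C(Oc2cc(OC)c(OC)c(OC)c2)=C(OC)C1(OC)C(=C)OCC | intermediate
10 | (3Z)-5-ethoxy-3,4-dimethoxy-2-(3,4,5-trimethoxyphenoxy)hexa-1,3,5-trien-1-one, dienylketene (not isolated) | O=C=C(Oc1cc(OC)c(OC)c(OC)c1)/C(OC)=C(OC)\C(=C)OCC | intermediate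
11 | 5-ethoxy-3,4-dimethoxy-2-(3,4,5-trimethoxyphenoxy)cyclohexa-2,4-dien-1-one (not isolated) | O=C1CC(OCC)=C(OC)C(OC)=C1Oc1cc(OC)c(OC)c(OC)c1 | intermediate
12 | 5-ethoxy-3,4-dimethoxy-2-(3,4,5-trimethoxyphenoxy)phenol (rings G and H) | Oc1cc(OCC)c(OC)c(OC)c1Oc1cc(OC)c(OC)c(OC)c1 | intermediate
13 | 4-bromo-3,5-dimethoxybenzaldehyde | O=Cc1cc(OC)c(Br)c(OC)c1 | starting material
14 | 4-[5-ethoxy-3,4-dimethoxy-2-(3,4,5-trimethoxyphenoxy)phenoxy]-3,5-dimethoxybenzaldehyde (rings F to H) | O=Cc1cc(OC)c(Oc2cc(OCC)c(OC)c(OC)c2Oc2cc(OC)c(OC)c(OC)c2)c(OC)c1 | intermediate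
15 | 4-[5-ethoxy-3,4-dimethoxy-2-(3,4,5-trimethoxyphenoxy)phenoxy]-3,5-dimethoxyphenyl formate (not isolated) | O=COc1cc(OC)c(Oc2cc(OCC)c(OC)c(OC)c2Oc2cc(OC)c(OC)c(OC)c2)c(OC)c1 | intermediate
16 | 4-[5-ethoxy-3,4-dimethoxy-2-(3,4,5-trimethoxyphenoxy)phenoxy]-3,5-dimethoxyphenol (trimer, hydroxyl on carbon 1 of ring F free) | Oc1cc(OC)c(Oc2cc(OCC)c(OC)c(OC)c2Oc2cc(OC)c(OC)c(OC)c2)c(OC)c1 | intermediate
17 | 3-methoxy-4-(aryloxy)cyclobut-3-ene-1,2-dione, aryloxy = 16 through the oxygen on carbon 1 of its ring F | COC1=C(Oc2cc(OC)c(Oc3cc(OCC)c(OC)c(OC)c3Oc3cc(OC)c(OC)c(OC)c3)c(OC)c2)C(=O)C1=O | intermediate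
18 | lithium alkoxide from addition of 7 to 17, racemic (not isolated) | [Li]OC1(C(=C)OCC)C(OC)=C(Oc2cc(OC)c(Oc3cc(OCC)c(OC)c(OC)c3Oc3cc(OC)c(OC)c(OC)c3)c(OC)c2)C1=O | intermediate
19 | racemic 4-(1-ethoxyvinyl)-3,4-dimethoxy-2-(aryloxy)cyclobut-2-en-1-one, aryloxy = 16 through the oxygen on carbon 1 of its ring F | O=C1C(Oc2cc(OC)c(Oc3cc(OCC)c(OC)c(OC)c3Oc3cc(OC)c(OC)c(OC)c3)c(OC)c2)=C(OC)C1(OC)C(=C)OCC | intermediate
20 | (3Z)-dienylketene from 19 (not isolated) | O=C=C(Oc1cc(OC)c(Oc2cc(OCC)c(OC)c(OC)c2Oc2cc(OC)c(OC)c(OC)c2)c(OC)c1)/C(OC)=C(OC)\C(=C)OCC | intermediate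
21 | cyclohexa-2,4-dien-1-one from 20, ring E before enolization (not isolated) | O=C1CC(OCC)=C(OC)C(OC)=C1Oc1cc(OC)c(Oc2cc(OCC)c(OC)c(OC)c2Oc2cc(OC)c(OC)c(OC)c2)c(OC)c1 | intermediate
22 | 5-ethoxy-3,4-dimethoxy-2-(aryloxy)phenol, aryloxy = 16 through the oxygen on carbon 1 of its ring F (tetramer, hydroxyl on carbon 1 of ring E free) | Oc1cc(OCC)c(OC)c(OC)c1Oc1cc(OC)c(Oc2cc(OCC)c(OC)c(OC)c2Oc2cc(OC)c(OC)c(OC)c2)c(OC)c1 | intermediate
23 | 3,5-dimethoxy-4-(aryloxy)benzaldehyde, aryloxy = 22 through the oxygen on carbon 1 of its ring E (rings D to H) | O=Cc1cc(OC)c(Oc2cc(OCC)c(OC)c(OC)c2Oc2cc(OC)c(Oc3cc(OCC)c(OC)c(OC)c3Oc3cc(OC)c(OC)c(OC)c3)c(OC)c2)c(OC)c1 | intermediate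
24 | aryl formate from 23 (not isolated) | O=COc1cc(OC)c(Oc2cc(OCC)c(OC)c(OC)c2Oc2cc(OC)c(Oc3cc(OCC)c(OC)c(OC)c3Oc3cc(OC)c(OC)c(OC)c3)c(OC)c2)c(OC)c1 | intermediate
25 | 3,5-dimethoxy-4-(aryloxy)phenol, aryloxy = 22 through the oxygen on carbon 1 of its ring E (pentamer, hydroxyl on carbon 1 of ring D free) | Oc1cc(OC)c(Oc2cc(OCC)c(OC)c(OC)c2Oc2cc(OC)c(Oc3cc(OCC)c(OC)c(OC)c3Oc3cc(OC)c(OC)c(OC)c3)c(OC)c2)c(OC)c1 | intermediate
26 | 3-methoxy-4-(aryloxy)cyclobut-3-ene-1,2-dione, aryloxy = 25 through the oxygen on carbon 1 of its ring D | COC1=C(Oc2cc(OC)c(Oc3cc(OCC)c(OC)c(OC)c3Oc3cc(OC)c(Oc4cc(OCC)c(OC)c(OC)c4Oc4cc(OC)c(OC)c(OC)c4)c(OC)c3)c(OC)c2)C(=O)C1=O | intermediate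
27 | lithium alkoxide from addition of 7 to 26, racemic (not isolated) | [Li]OC1(C(=C)OCC)C(OC)=C(Oc2cc(OC)c(Oc3cc(OCC)c(OC)c(OC)c3Oc3cc(OC)c(Oc4cc(OCC)c(OC)c(OC)c4Oc4cc(OC)c(OC)c(OC)c4)c(OC)c3)c(OC)c2)C1=O | intermediate
28 | racemic 4-(1-ethoxyvinyl)-3,4-dimethoxy-2-(aryloxy)cyclobut-2-en-1-one, aryloxy = 25 through the oxygen on carbon 1 of its ring D | O=C1C(Oc2cc(OC)c(Oc3cc(OCC)c(OC)c(OC)c3Oc3cc(OC)c(Oc4cc(OCC)c(OC)c(OC)c4Oc4cc(OC)c(OC)c(OC)c4)c(OC)c3)c(OC)c2)=C(OC)C1(OC)C(=C)OCC | intermediate
29 | (3Z)-dienylketene from 28 (not isolated) | O=C=C(Oc1cc(OC)c(Oc2cc(OCC)c(OC)c(OC)c2Oc2cc(OC)c(Oc3cc(OCC)c(OC)c(OC)c3Oc3cc(OC)c(OC)c(OC)c3)c(OC)c2)c(OC)c1)/C(OC)=C(OC)\C(=C)OCC | intermediate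
30 | cyclohexa-2,4-dien-1-one from 29, ring C before enolization (not isolated) | O=C1CC(OCC)=C(OC)C(OC)=C1Oc1cc(OC)c(Oc2cc(OCC)c(OC)c(OC)c2Oc2cc(OC)c(Oc3cc(OCC)c(OC)c(OC)c3Oc3cc(OC)c(OC)c(OC)c3)c(OC)c2)c(OC)c1 | intermediate
31 | 5-ethoxy-3,4-dimethoxy-2-(aryloxy)phenol, aryloxy = 25 through the oxygen on carbon 1 of its ring D (hexamer, hydroxyl on carbon 1 of ring C free) | Oc1cc(OCC)c(OC)c(OC)c1Oc1cc(OC)c(Oc2cc(OCC)c(OC)c(OC)c2Oc2cc(OC)c(Oc3cc(OCC)c(OC)c(OC)c3Oc3cc(OC)c(OC)c(OC)c3)c(OC)c2)c(OC)c1 | intermediate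
32 | 3,5-dimethoxy-4-(aryloxy)benzaldehyde, aryloxy = 31 through the oxygen on carbon 1 of its ring C (rings B to H) | O=Cc1cc(OC)c(Oc2cc(OCC)c(OC)c(OC)c2Oc2cc(OC)c(Oc3cc(OCC)c(OC)c(OC)c3Oc3cc(OC)c(Oc4cc(OCC)c(OC)c(OC)c4Oc4cc(OC)c(OC)c(OC)c4)c(OC)c3)c(OC)c2)c(OC)c1 | intermediate
33 | aryl formate from 32 (not isolated) | O=COc1cc(OC)c(Oc2cc(OCC)c(OC)c(OC)c2Oc2cc(OC)c(Oc3cc(OCC)c(OC)c(OC)c3Oc3cc(OC)c(Oc4cc(OCC)c(OC)c(OC)c4Oc4cc(OC)c(OC)c(OC)c4)c(OC)c3)c(OC)c2)c(OC)c1 | intermediate
34 | 3,5-dimethoxy-4-(aryloxy)phenol, aryloxy = 31 through the oxygen on carbon 1 of its ring C (heptamer, hydroxyl on carbon 1 of ring B free) | Oc1cc(OC)c(Oc2cc(OCC)c(OC)c(OC)c2Oc2cc(OC)c(Oc3cc(OCC)c(OC)c(OC)c3Oc3cc(OC)c(Oc4cc(OCC)c(OC)c(OC)c4Oc4cc(OC)c(OC)c(OC)c4)c(OC)c3)c(OC)c2)c(OC)c1 | intermediate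
35 | 3,5-dimethoxy-4-(aryloxy)benzaldehyde, aryloxy = 34 through the oxygen on carbon 1 of its ring B (rings A to H) | O=Cc1cc(OC)c(Oc2cc(OC)c(Oc3cc(OCC)c(OC)c(OC)c3Oc3cc(OC)c(Oc4cc(OCC)c(OC)c(OC)c4Oc4cc(OC)c(Oc5cc(OCC)c(OC)c(OC)c5Oc5cc(OC)c(OC)c(OC)c5)c(OC)c4)c(OC)c3)c(OC)c2)c(OC)c1 | intermediate
36 | aryl formate from 35 (not isolated) | O=COc1cc(OC)c(Oc2cc(OC)c(Oc3cc(OCC)c(OC)c(OC)c3Oc3cc(OC)c(Oc4cc(OCC)c(OC)c(OC)c4Oc4cc(OC)c(Oc5cc(OCC)c(OC)c(OC)c5Oc5cc(OC)c(OC)c(OC)c5)c(OC)c4)c(OC)c3)c(OC)c2)c(OC)c1 | intermediate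
37 | 3,5-dimethoxy-4-(aryloxy)phenol, aryloxy = 34 through the oxygen on carbon 1 of its ring B (octamer, seventeen OMe, three OEt, hydroxyl on carbon 4 of ring A free) | Oc1cc(OC)c(Oc2cc(OC)c(Oc3cc(OCC)c(OC)c(OC)c3Oc3cc(OC)c(Oc4cc(OCC)c(OC)c(OC)c4Oc4cc(OC)c(Oc5cc(OCC)c(OC)c(OC)c5Oc5cc(OC)c(OC)c(OC)c5)c(OC)c4)c(OC)c3)c(OC)c2)c(OC)c1 | intermediate
38 | CNP0206369.0 (free octamer, rings A to H, twenty-one hydroxyls) | Oc1cc(O)c(Oc2cc(O)c(Oc3cc(O)c(O)c(O)c3Oc3cc(O)c(Oc4cc(O)c(O)c(O)c4Oc4cc(O)c(Oc5cc(O)c(O)c(O)c5Oc5cc(O)c(O)c(O)c5)c(O)c4)c(O)c3)c(O)c2)c(O)c1 | target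

Total step count: 21. Longest linear sequence: 20 steps (steps 1 to 3 and 5 to 21, from 1 to 38); step 4 is a one-step side branch that supplies reagent 7, and compounds 4, 6 and 13 are purchased.

Steps most likely to fail

Step 7 (the same coupling recurs in steps 12, 17 and 19). The bromine-bearing carbon of 13 is flanked by two methoxy groups and phenol 12 carries an ortho aryloxy group. The C–O bond formation may therefore stall, while 13 is hydrodebrominated and the electron-rich phenoxide is oxidised. The fallback sets out from 12 and dispenses with CuI. The bond is made by uncatalysed nucleophilic aromatic substitution with purchased 4-fluoro-3,5-dimethoxybenzaldehyde (O=Cc1cc(OC)c(F)c(OC)c1; Cs2CO3, DMSO, 120 °C). The para-formyl group stabilises the Meisenheimer adduct, and fluoride is small enough to tolerate both ortho substituents. This gives 14 directly, where the route is rejoined; no compound outside the list is made (F0).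

Step 5 (recurring in steps 10 and 15). The organolithium may fail to discriminate between the two ring carbonyls, or may add in conjugate fashion and expel the aryloxide. The fallback sets out from 2 and two equivalents of 4 (i-Pr2NEt, CH2Cl2), which should give the symmetrical 3,4-bis(3,4,5-trimethoxyphenoxy)cyclobut-3-ene-1,2-dione F1, whose two carbonyls are equivalent. Addition of 7 gives the lithium alkoxide F2, and MeOTf converts it into racemic 4-(1-ethoxyvinyl)-4-methoxy-2,3-bis(3,4,5-trimethoxyphenoxy)cyclobut-2-en-1-one F3. Methanol with catalytic K2CO3 at 0 °C should then exchange only the aryloxy group on carbon 3 of the four-membered ring, the vinylogous aryl ester position β to the carbonyl, by addition–elimination. This returns one equivalent of 4 and rejoins the route at 9.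

Step 21. Cleavage of twenty ethers may stay incomplete, and the very polar, air-sensitive polyphenol may be oxidised or lost during isolation. The fallback sets out from 37. The crude product of the BBr3 treatment is not purified but per-acetylated (Ac2O, pyridine, DMAP) to the henicosaacetate of the target F4. This compound should be stable to air and silica, so it can be chromatographed, and fractions that still carry alkyl groups can be resubmitted. Acid-catalysed methanolysis of F4 (HCl in degassed MeOH, rt) then leaves only volatile by-products and comes back to the route at 38.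

Further compounds
F0 | step 7 | none | none
F1 | step 5 | 3,4-bis(3,4,5-trimethoxyphenoxy)cyclobut-3-ene-1,2-dione | O=C1C(=O)C(Oc2cc(OC)c(OC)c(OC)c2)=C1Oc1cc(OC)c(OC)c(OC)c1
F2 | step 5 | lithium 1-(1-ethoxyvinyl)-4-oxo-2,3-bis(3,4,5-trimethoxyphenoxy)cyclobut-2-en-1-olate, racemic | [Li]OC1(C(=C)OCC)C(Oc2cc(OC)c(OC)c(OC)c2)=C(Oc2cc(OC)c(OC)c(OC)c2)C1=O
F3 | step 5 | racemic 4-(1-ethoxyvinyl)-4-methoxy-2,3-bis(3,4,5-trimethoxyphenoxy)cyclobut-2-en-1-one | O=C1C(Oc2cc(OC)c(OC)c(OC)c2)=C(Oc2cc(OC)c(OC)c(OC)c2)C1(OC)C(=C)OCC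
F4 | step 21 | henicosaacetate of 38 (all twenty-one hydroxyls acetylated) | CC(=O)Oc1cc(OC(C)=O)c(Oc2cc(OC(C)=O)c(Oc3cc(OC(C)=O)c(OC(C)=O)c(OC(C)=O)c3Oc3cc(OC(C)=O)c(Oc4cc(OC(C)=O)c(OC(C)=O)c(OC(C)=O)c4Oc4cc(OC(C)=O)c(Oc5cc(OC(C)=O)c(OC(C)=O)c(OC(C)=O)c5Oc5cc(OC(C)=O)c(OC(C)=O)c(OC(C)=O)c5)c(OC(C)=O)c4)c(OC(C)=O)c3)c(OC(C)=O)c2)c(OC(C)=O)c1
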